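The data stem from a simulated flask on assumed constants; noise was put on by code.

At 8.5 min in the east flask I want the share of starting material left, and I reach it by going down the rates of the two finished flasks, from fastest to slowest.

all flasks: partner 2.00 M; catalyst 0.00200 M
- south-east: starting material 1.00 M
- west: starting material 0.500 M
- east: starting material 0.290 M; time 8.5 min

| run | time / min | [starting material] / M |
|---|---|---|
| south-east run | 0.38 | 0.933 |
| south-east run | 1.1 | 0.838 |
| south-east run | 2.2 | 0.724 |
| south-east run | 3.5 | 0.632 |
| south-east run | 5.0 | 0.542 |
| south-east run | 6.6 | 0.483 |
| south-east run | 8.5 | 0.416 |
| west run | 0.38 | 0.443 |
| west run | 1.1 | 0.377 |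
| west run | 2.2 | 0.300 |
| west run | 3.5 | 0.240 |
| west run | 5.0 | 0.188 |
| west run | 6.6 | 0.161 |
| west run | 8.5 | 0.122 |

(readings scatter by 0.003 M)

- the exponent of [starting material] in the starting rate at the charge of the south-east run (at the point where two percent of the starting material have become product) (one fixed amount of product, the same in the runs compared)
- starting material in the east run at 8.5 min, as a share of the starting material charged

- Overall: starting material + partner -> product, with catalyst as catalyst.
- Constant volume, constant temperature.
- A reading of a species includes what of it is bound.
- An order is taken over about fifteen percent of the charge, up and down.

The first rung is the opening: over the first 0.38 min the south-east flask loses 0.176 M min⁻¹ and the west flask 0.150 M min⁻¹, so the charge matters little, and I read a rough order in c(starting material) of 0.233. On the next rung, between its last two readings, the south-east flask holds about the c(starting material) of the fresh west flask, yet it loses 0.0353 M min⁻¹, slower than that opening by a factor of 4.25, so I take the product made as the brake (product inhibition).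

If shares set the pace, equal shares should come at equal values of one measure. The east flask at 8.5 min stands at 14.7 min on the west clock, the time read multiplied by the west charge and divided by the charge of the flask read. The south-east flask keeps 41.6 % at 4.25 min on that clock, and the west flask, interpolated, reaches that share at 4.42 min, a difference of 3.91 %.

The slowest rung is the west tail, 0.0189 M min⁻¹ after 5.0 min, where the logarithm of the share falls by 0.124 min⁻¹. Extending that line from the last west reading to 14.7 min on the west clock gives me an estimate of 11.4 % for the east flask.

The forecast gives an order of 0.18 and a share of 13.3 %, above my share, holding that “so product inhibits strongly”.

The flask gives an order of 0.26 and a share of 12.7 %.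

    catalyst + starting material ⇌ catalyst-substrate complex, settled at all times (1.940 M⁻¹)
    catalyst-substrate complex + partner ⇌ ternary complex, settled at all times (1.310 M⁻¹)
    ternary complex → product + catalyst (139.2 min⁻¹)
    starting material + partner → product (0.009000 M⁻¹ min⁻¹)
    catalyst + product ⇌ catalyst-product complex, settled at all times (23.20 M⁻¹)

At 14.7 min on the west clock the east flask keeps 1.3 percentage points more than my extended tail. The same clock, which puts the east flask's 8.5 min at 14.7 min, carries to a second case: the south-east flask has made product equal to half of its charge at 6.05 min, which on that clock is 3.02 min, and the west flask took 3.24 min. The slow tail comes from catalyst held as catalyst-product complex: without that joining, the east flask at 8.5 min keeps 0.0160 % instead of 12.7 %.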